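**Plan**

- Retrosynthesis cuts ring B (the non-aromatic ring; C1 carbonyl, C2 benzyl-bearing, C3 enol, C4 quaternary, C5 enol, C6 butanoyl-bearing) from ring A at the ArCH2–C2 bond, then removes the butanoyl group at C6, then opens ring B at C4–C5 (quaternary carbon to enol carbon) and further at C5–C6 and C1–C2, down to the ketene Me(prenyl)C=C=O and two molecules of ethoxyethyne.
- Enabling feature: C4 of ring B carries methyl and prenyl (no hydrogen, cannot aromatise) and C1, C3, C5 all carry oxygen. Such a 6,6-disubstituted 3,5-dioxygenated cyclohexa-2,4-dienone is the direct product of a 6π-electrocyclisation of a 3,5-dialkoxy-dienylketene, the ketene carbon becoming C5 and the disubstituted terminus C4.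
- Forward: acid chloride → ketene + alkyne → cyclobutenone; the cyclobutenone and a second alkyne give ring B in one thermal cascade (step 4); hydrolysis gives a prochiral trione.
- Stereochemistry: C4 is the only stereocentre. It is set in step 6 by a catalyst-controlled iodoetherification that ties the prenyl alkene to one of the two enantiotopic enol oxygens (temporary pyran ring), made permanent by butanoylation (step 7), and the ring is removed with zinc (step 8).
- Ring A (from 2,4,6-trihydroxybenzaldehyde by O-methylation and C-acylation) is joined last through its aldehyde carbon by reductive alkylation (step 11).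

Key step: step 4

Assumption: ring B compounds are drawn as one enol tautomer and descriptors refer to the tautomer drawn (the target is R at the quaternary carbon); the hand of the step 6 catalyst that gives the (3S,4aR) iodo ether is meant, and a first run shows which that is.

**Step 1**
Reactants: 1 propanoic acid; 2 1-bromo-3-methylbut-2-ene
Product: 4 2,5-dimethylhex-4-enoic acid (racemic), via dilithium enediolate 3 (not isolated)
Conditions: LiN(i-Pr)2 (2.2 equiv), THF, 0 °C; then 2, 0 °C to rt; aq. HCl work-up
Reagents that add atoms: none
Why: α-Alkylation of the carboxylic acid dianion with the allylic bromide at its primary carbon (SN2) is standard; the new stereocentre is racemic and is lost in step 3.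

**Step 2**
Reactants: 4 2,5-dimethylhex-4-enoic acid
Product: 5 2,5-dimethylhex-4-enoyl chloride (racemic)
Conditions: (COCl)2, DMF (cat.), CH2Cl2, 0 °C to rt
Reagents that add atoms: oxalyl chloride, O=C(Cl)C(Cl)=O
Why: Standard acid chloride formation; the trisubstituted alkene should not react.

**Step 3**
Reactants: 5 2,5-dimethylhex-4-enoyl chloride; 6 ethoxyethyne
Product: 8 3-ethoxy-4-methyl-4-(3-methylbut-2-en-1-yl)cyclobut-2-en-1-one (racemic), via ketene 7 (not isolated)
Conditions: Et3N (1.3 equiv), 6 (3 equiv), CH2Cl2, 0 °C to 40 °C, sealed vessel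
Reagents that add atoms: none
Why: Dehydrochlorination gives the dialkylketene, which undergoes the known thermal ketene–ynol ether [2+2] cycloaddition (ketene carbonyl carbon to the terminal alkyne carbon) to the 3-ethoxycyclobutenone; C4 of the ring is racemic and is opened again in step 4.

**Step 4**
Reactants: 8 3-ethoxy-4-methyl-4-(3-methylbut-2-en-1-yl)cyclobut-2-en-1-one; 6 ethoxyethyne
Product: 12 3,5-diethoxy-6-methyl-6-(3-methylbut-2-en-1-yl)cyclohexa-2,4-dien-1-one (racemic), via vinylketene 9 (not isolated), via alkenylcyclobutenone 10 (not isolated), via dienylketene 11 (not isolated)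
Conditions: 6 (4 equiv), toluene, 90 °C, sealed tube
Reagents that add atoms: none
Why: At 90 °C cyclobutenone 8 opens (4π-electrocyclic) to vinylketene 9, whose ketene C=C adds to ynol ether 6 ([2+2], ketene carbonyl carbon to the nucleophilic terminal alkyne carbon) to give 10; a second 4π opening gives dienylketene 11, and thermal disrotatory 6π-electrocyclisation of its isomer with C2 and C5 cis joins the ketene carbon to the methyl/prenyl-bearing terminus and closes ring B. The closest known reaction type is the Danheiser benzannulation of cyclobutenones with alkoxyalkynes, which here must stop at the cyclohexa-2,4-dienone because the new sp3 carbon has no hydrogen to lose. The ring closes by a pericyclic 6π-electrocyclisation with all six ring carbons in the cyclic array, not by an ionic exo or endo closure. The quaternary carbon forms without control, as the racemate, which is accepted because step 5 makes it prochiral and step 6 sets it. The step needs the regiochemistry of the [2+2] event, secured by the polarisation of 6 so that oxygen ends on C3 and C5 of 12, and capture of 9 by 6 faster than its unimolecular escapes (1,5-hydrogen shift, intramolecular [2+2] with the prenyl alkene), secured by an excess of the strongly nucleophilic alkyne; the isomer of 11 that cannot cyclise returns through 10.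

**Step 5**
Reactants: 12 3,5-diethoxy-6-methyl-6-(3-methylbut-2-en-1-yl)cyclohexa-2,4-dien-1-one
Product: 14 3,5-dihydroxy-4-methyl-4-(3-methylbut-2-en-1-yl)cyclohexa-2,5-dien-1-one (achiral by tautomerism), via monoethyl enol ether 13 (not isolated)
Conditions: 2 M HCl, THF, rt
Reagents that add atoms: water, O
Why: Acid hydrolysis of both vinylogous ester groups (conjugate addition of water, loss of ethanol) should give the tautomerically symmetric trione, in which the quaternary carbon is prochiral and no stereocentre remains.

**Step 6**
Reactants: 14 3,5-dihydroxy-4-methyl-4-(3-methylbut-2-en-1-yl)cyclohexa-2,5-dien-1-one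
Product: 15 (3S,4aR)-3-iodo-2,2,4a-trimethyl-3,4-dihydro-2H-chromene-5,7(4aH,6H)-dione (iodine and angular methyl trans)
Conditions: N-iodosuccinimide (1.0 equiv), 1-[3,5-bis(trifluoromethyl)phenyl]-3-[trans-2-(dipentylamino)cyclohexyl]urea (10 mol%; enantiomer chosen for the (3S,4aR) configuration of 15), toluene, −40 °C
Reagents that add atoms: N-iodosuccinimide, O=C1CCC(=O)N1I
Why: Proposed new method: the tertiary amine of the catalyst pairs with the vinylogous acid (acidity like a carboxylic acid) while its urea binds the N-iodo imide, so iodonium is delivered to one face of the prenyl C=C and an enol oxygen attacks the tertiary alkene carbon anti to iodine (6-endo, Markovnikov) through a chair-like transition state with the angular methyl pseudo-axial and iodine equatorial; with the alkene face fixed by the catalyst only one of the two enantiotopic enol oxygens can close in this chair, which turns the prochiral quaternary carbon into the (4aR) stereocentre and gives the trans iodide, the diastereomers being separable and returnable to 14 with zinc; the closest known reaction types are aminourea-catalysed enantioselective iodolactonisation of alkenoic acids and catalytic desymmetrising haloetherification of alkenyl 1,3-diols.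

**Step 7**
Reactants: 15 (3S,4aR)-3-iodo-2,2,4a-trimethyl-3,4-dihydro-2H-chromene-5,7(4aH,6H)-dione; 16 butanoyl chloride
Product: 18 (3S,4aR)-6-butanoyl-7-hydroxy-3-iodo-2,2,4a-trimethyl-3,4-dihydro-2H-chromen-5(4aH)-one, via enol butanoate 17 (not isolated)
Conditions: Et3N, CH2Cl2, 0 °C; then 4-(dimethylamino)pyridine (0.3 equiv), rt
Reagents that add atoms: none
Why: O-Acylation of the free 1,3-dione followed by 4-(dimethylamino)pyridine-catalysed O-to-C acyl migration (the standard route to 2-acylcyclohexane-1,3-diones) should place butanoyl on C6, the only carbon flanked by two carbonyls; both stereocentres are untouched.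

**Step 8**
Reactants: 18 (3S,4aR)-6-butanoyl-7-hydroxy-3-iodo-2,2,4a-trimethyl-3,4-dihydro-2H-chromen-5(4aH)-one
Product: 19 (R)-2-butanoyl-3,5-dihydroxy-4-methyl-4-(3-methylbut-2-en-1-yl)cyclohexa-2,5-dien-1-one
Conditions: Zn dust, AcOH, THF, rt
Reagents that add atoms: none
Why: Boord-type reductive elimination of the β-iodo ether (zinc inserts into C–I, the β-oxygen leaves as the stabilised trione enolate) should restore the prenyl alkene and the enol; the quaternary stereocentre is not involved and is now permanent because butanoyl distinguishes its two sides.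

**Step 9**
Reactants: 20 2,4,6-trihydroxybenzaldehyde
Product: 21 2,6-dihydroxy-4-methoxybenzaldehyde
Conditions: MeI (1.0 equiv), K2CO3 (1.0 equiv), DMF, rt
Reagents that add atoms: iodomethane, CI
Why: Williamson etherification should be selective for the 4-hydroxyl, which is para to the formyl group, not hydrogen-bonded to it and the most acidic.

**Step 10**
Reactants: 21 2,6-dihydroxy-4-methoxybenzaldehyde; 22 hexanoic anhydride
Product: 23 3-hexanoyl-2,6-dihydroxy-4-methoxybenzaldehyde
Conditions: BF3·OEt2, 70 °C; then aq. MeOH, reflux
Reagents that add atoms: none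
Why: Friedel–Crafts acylation (possibly through O-acylation and Fries rearrangement) can only occur at C3 or C5, which are equivalent by symmetry, so one regioisomer must result; BF3 should not cleave the methyl ether.

**Step 11**
Reactants: 19 (R)-2-butanoyl-3,5-dihydroxy-4-methyl-4-(3-methylbut-2-en-1-yl)cyclohexa-2,5-dien-1-one; 23 3-hexanoyl-2,6-dihydroxy-4-methoxybenzaldehyde
Product: 25 target CNP0219201.1, via benzylidene trione 24 (not isolated)
Conditions: diethyl 2,6-dimethyl-1,4-dihydropyridine-3,5-dicarboxylate (1.1 equiv), L-proline (20 mol%), CH2Cl2, rt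
Reagents that add atoms: none
Why: Three-component reductive alkylation: amine-catalysed Knoevenagel condensation of the aldehyde with C6–H of 19 (its only free nucleophilic carbon) gives the benzylidene trione, which is reduced in situ by hydride transfer from the dihydropyridine; the quaternary stereocentre has no α-hydrogen and is not affected.

**Compound list**

1 | propanoic acid | CCC(=O)O | starting material
2 | 1-bromo-3-methylbut-2-ene (prenyl bromide) | CC(C)=CCBr | starting material
3 | dilithium enediolate of propanoic acid | CC=C([O-])[O-].[Li+].[Li+] | intermediate (not isolated)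
4 | 2,5-dimethylhex-4-enoic acid (racemic) | CC(CC=C(C)C)C(=O)O | intermediate
5 | 2,5-dimethylhex-4-enoyl chloride (racemic) | CC(CC=C(C)C)C(Cl)=O | intermediate
6 | ethoxyethyne | CCOC#C | starting material
7 | 2,5-dimethylhexa-1,4-dien-1-one (methyl prenyl ketene) | CC(CC=C(C)C)=C=O | intermediate (not isolated)
8 | 3-ethoxy-4-methyl-4-(3-methylbut-2-en-1-yl)cyclobut-2-en-1-one (racemic) | CCOC1=CC(=O)C1(C)CC=C(C)C | intermediate
9 | 3-ethoxy-4,7-dimethylocta-1,3,6-trien-1-one (vinylketene, C3=C4 geometry mixed) | O=C=CC(OCC)=C(C)CC=C(C)C | intermediate (not isolated)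
10 | 3-ethoxy-4-(1-ethoxy-2,5-dimethylhexa-1,4-dien-1-yl)cyclobut-2-en-1-one (racemic) | CCOC1=CC(=O)C1C(OCC)=C(C)CC=C(C)C | intermediate (not isolated)
11 | (3E)-3,5-diethoxy-6,9-dimethyldeca-1,3,5,8-tetraen-1-one (dienylketene, C2 and C5 cis) | O=C=C/C(OCC)=C\C(OCC)=C(C)CC=C(C)C | intermediate (not isolated)
12 | 3,5-diethoxy-6-methyl-6-(3-methylbut-2-en-1-yl)cyclohexa-2,4-dien-1-one (racemic) | O=C1C=C(OCC)C=C(OCC)C1(C)CC=C(C)C | intermediate
13 | 5-ethoxy-3-hydroxy-6-methyl-6-(3-methylbut-2-en-1-yl)cyclohexa-2,4-dien-1-one (racemic) | O=C1C=C(O)C=C(OCC)C1(C)CC=C(C)C | intermediate (not isolated)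
14 | 3,5-dihydroxy-4-methyl-4-(3-methylbut-2-en-1-yl)cyclohexa-2,5-dien-1-one (achiral) | O=C1C=C(O)C(C)(CC=C(C)C)C(O)=C1 | intermediate
15 | (3S,4aR)-3-iodo-2,2,4a-trimethyl-3,4-dihydro-2H-chromene-5,7(4aH,6H)-dione | CC1(C)OC2=CC(=O)CC(=O)[C@]2(C)C[C@@H]1I | intermediate
16 | butanoyl chloride | CCCC(Cl)=O | starting material
17 | (3S,4aR)-3-iodo-2,2,4a-trimethyl-5-oxo-3,4,4a,5-tetrahydro-2H-chromen-7-yl butanoate | CCCC(=O)OC1=CC(=O)[C@]2(C)C[C@H](I)C(C)(C)OC2=C1 | intermediate (not isolated)
18 | (3S,4aR)-6-butanoyl-7-hydroxy-3-iodo-2,2,4a-trimethyl-3,4-dihydro-2H-chromen-5(4aH)-one | CCCC(=O)C1=C(O)C=C2OC(C)(C)[C@@H](I)C[C@@]2(C)C1=O | intermediate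
19 | (R)-2-butanoyl-3,5-dihydroxy-4-methyl-4-(3-methylbut-2-en-1-yl)cyclohexa-2,5-dien-1-one | O=C1C=C(O)[C@@](C)(CC=C(C)C)C(O)=C1C(=O)CCC | intermediate
20 | 2,4,6-trihydroxybenzaldehyde | O=Cc1c(O)cc(O)cc1O | starting material
21 | 2,6-dihydroxy-4-methoxybenzaldehyde | COc1cc(O)c(C=O)c(O)c1 | intermediate
22 | hexanoic anhydride | CCCCCC(=O)OC(=O)CCCCC | starting material
23 | 3-hexanoyl-2,6-dihydroxy-4-methoxybenzaldehyde | CCCCCC(=O)c1c(OC)cc(O)c(C=O)c1O | intermediate
24 | benzylidene trione from 19 and 23 (quaternary carbon arranged as in 19, descriptor S in this tautomer by a priority change only; alkene geometry not defined) | CCCCCC(=O)c1c(OC)cc(O)c(C=C2C(=O)[C@@](C)(CC=C(C)C)C(O)=C(C(=O)CCC)C2=O)c1O | intermediate (not isolated)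
25 | CNP0219201.1, (R) at the quaternary carbon | CCCCCC(=O)c1c(OC)cc(O)c(CC2=C(O)[C@@](C)(CC=C(C)C)C(O)=C(C(=O)CCC)C2=O)c1O | target

**Step count**

Total: 11 steps. Longest linear sequence: 9 steps (steps 1 to 8, then step 11).

**Steps most likely to fail**

1. Step 6 (Proposed new method). Electrophilic iodine may be taken up at the nucleophilic enol carbons or passed to the alkene without the catalyst, and closure may occur through an enol carbon (carbocyclisation) or in the 5-exo mode; each of these would lower the enantiomeric purity of the quaternary carbon. Fallback with known chemistry, setting out from 14 and returning at 19: 14 is O-acylated with butanoyl chloride 16 and Et3N to 3-hydroxy-4-methyl-4-(3-methylbut-2-en-1-yl)-5-oxocyclohexa-1,3-dien-1-yl butanoate F1, which 4-(dimethylamino)pyridine rearranges to racemic 2-butanoyl-3,5-dihydroxy-4-methyl-4-(3-methylbut-2-en-1-yl)cyclohexa-2,5-dien-1-one F2. Classical resolution by fractional crystallisation with 1-phenylethylamine (the amine enantiomer that gives the less soluble salt with the (R)-acid is used) should give the 1-phenylethylammonium salt of 19 F3, from which dilute HCl liberates 19.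

2. Step 4. Vinylketene 9 may escape by 1,5-hydrogen shift from its cis alkyl group or by intramolecular [2+2] addition to the prenyl alkene before it meets the alkyne, and ethoxyethyne may decompose thermally. Fallback, setting out from 2 and returning at 14: commercial methyl 2-methyl-3-oxobutanoate is alkylated with 2 (K2CO3, acetone, reflux) to methyl 2-methyl-2-(3-methylbut-2-en-1-yl)-3-oxobutanoate F4. Claisen condensation of its methyl ketone with ethyl acetate (NaH, THF) gives methyl 2-methyl-2-(3-methylbut-2-en-1-yl)-3,5-dioxohexanoate F5. The diketone dianion (LiN(i-Pr)2, 2.2 equiv, THF, 0 °C) then closes ring B by Dieckmann-type attack of the terminal carbon on the ester, giving 14 after acidification; this closes the ring at a different bond and needs no alkyne.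

3. Step 11. Condensation of the doubly hydrogen-bonded, electron-rich aldehyde may be slow, and the benzylidene intermediate may be lost by addition of a second trione or by cyclodehydration onto a ring A hydroxyl. Fallback, setting out from 23 and returning at 25: reductive amination of 23 with dimethylamine and NaBH(OAc)3 gives the Mannich base 1-[3-(dimethylaminomethyl)-2,4-dihydroxy-6-methoxyphenyl]hexan-1-one F6. Heated with 19 in toluene, it loses dimethylamine and C6 of 19 adds to the benzylic carbon to give 25.

**Further compounds**

F1 | step 6 | 3-hydroxy-4-methyl-4-(3-methylbut-2-en-1-yl)-5-oxocyclohexa-1,3-dien-1-yl butanoate (racemic enol ester) | CCCC(=O)OC1=CC(=O)C(C)(CC=C(C)C)C(O)=C1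
F2 | step 6 | racemic 2-butanoyl-3,5-dihydroxy-4-methyl-4-(3-methylbut-2-en-1-yl)cyclohexa-2,5-dien-1-one | O=C1C=C(O)C(C)(CC=C(C)C)C(O)=C1C(=O)CCC
F3 | step 6 | 1-phenylethylammonium salt of 19 (hand of the amine not drawn) | CCCC(=O)C1=C([O-])[C@](C)(CC=C(C)C)C(O)=CC1=O.CC([NH3+])c1ccccc1
F4 | step 4 | methyl 2-methyl-2-(3-methylbut-2-en-1-yl)-3-oxobutanoate (racemic) | COC(=O)C(C)(CC=C(C)C)C(C)=O
F5 | step 4 | methyl 2-methyl-2-(3-methylbut-2-en-1-yl)-3,5-dioxohexanoate (racemic) | COC(=O)C(C)(CC=C(C)C)C(=O)CC(C)=O
F6 | step 11 | 1-[3-(dimethylaminomethyl)-2,4-dihydroxy-6-methoxyphenyl]hexan-1-one | CCCCCC(=O)c1c(OC)cc(O)c(CN(C)C)c1O
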